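**Retrosynthetic overview**

- Ring labels: A = hydroquinone ring, B = para-phenylene, C = catechol ring, D = meta-phenylene. The plan rests on the unit O–C(ring A)–C(ring A)–CH2–CH2(ring B). The ethano chain sits on the ring A carbon next to the oxygen bound to ring D. Its far carbon is benzylic to ring B and para to the ring B–O–ring C oxygen. Tying that carbon to the ring A oxygen draws a 2-aryl-5-methoxy-2,3-dihydrobenzofuran.
- Both free OH groups are masked as methyl ethers (BBr3 last). The 18-membered ring is opened at the ring A O–C3(ring D) aryl ether, which is made by intramolecular Ullmann coupling of a ring D bromide.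
- The ring A phenol is reconnected to the ring B benzylic carbon (reverse of an ionic hydrogenation). The dihydrofuran is then cut by an oxidative [3+2] cycloaddition into 4-methoxyphenol and a ring B styrene that already carries rings C and D.
- The styrene comes from isovanillin (ring C), 3-bromobenzyl bromide (ring D) and 4-fluorobenzaldehyde (ring B) by Wittig olefination, diimide reduction, SNAr and Wittig methylenation.
- Ring order: the temporary dihydrofuran ring forms in step 6, is opened in step 7, and the macrocycle closes in step 8. The four benzene rings are bought.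

Key step: step 6

Remark on the chemistry: the target SMILES holds no stereodescriptor and the 18-membered ring is taken as conformationally mobile, so no stereochemical element has to survive to the end.

Step 1
Reactants: 1 3-bromobenzyl bromide
Product: 2 (3-bromobenzyl)triphenylphosphonium bromide
Conditions: PPh3, toluene, reflux
Reagents that add atoms: triphenylphosphine, c1ccc(cc1)P(c1ccccc1)c1ccccc1
Why: SN2 quaternisation of PPh3 (phosphonium salt formation for a Wittig reaction) takes place only at the benzylic bromide, because the aryl C–Br bond is inert to a neutral phosphine, and the salt should precipitate from toluene.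

Step 2
Reactants: 2 (3-bromobenzyl)triphenylphosphonium bromide; 3 isovanillin (3-hydroxy-4-methoxybenzaldehyde)
Product: 5 (E/Z)-5-[2-(3-bromophenyl)ethenyl]-2-methoxyphenol, via 3-bromobenzylidene(triphenyl)phosphorane 4 (not isolated)
Conditions: KOtBu (2.2 equiv), THF, 0 °C → rt; then 1 M HCl
Reagents that add atoms: none
Why: Wittig olefination with the semistabilised ylide 4, in which the extra base holds the phenol of 3 as a phenoxide that is meta to the formyl group and so does not deactivate it by conjugation, and in which the alkene geometry is of no account because the double bond is saturated in step 3.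

Step 3
Reactants: 5 (E/Z)-5-[2-(3-bromophenyl)ethenyl]-2-methoxyphenol
Product: 6 5-[2-(3-bromophenyl)ethyl]-2-methoxyphenol
Conditions: TsNHNH2, NaOAc, DME–H2O, reflux
Reagents that add atoms: none
Why: Diimide reduction, in which HN=NH released from TsNHNH2 delivers H2 to the nonpolar C=C bond through a concerted cyclic transition state and, unlike hydrogenation over palladium, leaves the aryl C–Br bond intact.

Step 4
Reactants: 6 5-[2-(3-bromophenyl)ethyl]-2-methoxyphenol; 7 4-fluorobenzaldehyde
Product: 8 4-{5-[2-(3-bromophenyl)ethyl]-2-methoxyphenoxy}benzaldehyde
Conditions: K2CO3, DMF, 120 °C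
Reagents that add atoms: none
Why: Nucleophilic aromatic substitution (SNAr, addition–elimination), in which the phenoxide of 6 adds to the fluorine-bearing carbon of 7 that the para formyl group activates, whereas the unactivated ring D bromide does not react.

Step 5
Reactants: 8 4-{5-[2-(3-bromophenyl)ethyl]-2-methoxyphenoxy}benzaldehyde
Product: 9 1-bromo-3-{2-[3-(4-ethenylphenoxy)-4-methoxyphenyl]ethyl}benzene (ring B styrene carrying rings C and D)
Conditions: Ph3PCH3Br, KOtBu, THF, 0 °C → rt
Reagents that add atoms: methyltriphenylphosphonium bromide, [Br-].C[P+](c1ccccc1)(c1ccccc1)c1ccccc1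
Why: Wittig methylenation with the non-stabilised ylide Ph3P=CH2 turns the non-enolisable aryl aldehyde into the terminal styrene under conditions that leave the aryl ethers and the aryl bromide alone.

Step 6
Reactants: 9 1-bromo-3-{2-[3-(4-ethenylphenoxy)-4-methoxyphenyl]ethyl}benzene; 10 4-methoxyphenol
Product: 12 (±)-2-(4-{5-[2-(3-bromophenyl)ethyl]-2-methoxyphenoxy}phenyl)-5-methoxy-2,3-dihydro-1-benzofuran, via 4-methoxyphenoxenium ion 11 (not isolated)
Conditions: Ru(bpz)3(PF6)2 (2 mol %), (NH4)2S2O8 (2 equiv), 10 (2 equiv, in portions), MeCN, blue LEDs, rt
Reagents that add atoms: none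
Why: Persulfate quenches photoexcited Ru(bpz)3(PF6)2, and the trivalent ruthenium complex and the sulfate radical anion formed in this way take two electrons and one proton from 10 to give 11, an oxocarbenium-type cation that is electrophilic at the ring carbons next to its carbonyl group. The CH2 terminus of 9 bonds to one of these carbons (new C(ring A)–CH2 bond), the charge moves to the benzylic carbon where the para aryloxy oxygen of ring B carries it, the dienone oxygen adds to this carbon (new O–CH(ring B) bond) and proton loss restores aromatic ring A. The closest known reaction type is the visible-light photocatalytic, or hypervalent-iodine-mediated, oxidative [3+2] cycloaddition of para-alkoxyphenols with electron-rich styrenes to 2-aryl-2,3-dihydrobenzofurans. The dihydrofuran ring therefore closes stepwise, by the intermolecular C–C bond first and then by 5-exo-trig capture of the quinone-methide-like cation by oxygen. The new stereocentre C2 has no controlling element, forms as the racemate and is deleted in step 7. The step needs oxidation of 10 ahead of the styrene and the aryl ethers of 9, which the much lower oxidation potential of a free para-methoxyphenol secures, and it needs bonding at an ortho carbon with the aryl group ending next to oxygen, which the methoxy-blocked para position, the equivalence of the two ortho carbons and the benzylic stabilisation of the cation secure.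

Step 7
Reactants: 12 (±)-2-(4-{5-[2-(3-bromophenyl)ethyl]-2-methoxyphenoxy}phenyl)-5-methoxy-2,3-dihydro-1-benzofuran
Product: 14 2-[2-(4-{5-[2-(3-bromophenyl)ethyl]-2-methoxyphenoxy}phenyl)ethyl]-4-methoxyphenol, via ring-opened benzylic cation 13 (not isolated)
Conditions: Et3SiH (5 equiv), CF3CO2H–CH2Cl2 (1:1), 0.02 M, 0 °C → rt
Reagents that add atoms: none
Why: Ionic hydrogenation, in which protonation of the ring oxygen lets the benzylic C–O bond ionise to cation 13, stabilised by the para aryloxy oxygen of ring B and reduced irreversibly to CH2 by Et3SiH, while the aryl bromide, the methyl ethers and the diaryl ether hold no C–O bond that can ionise to a stabilised cation and the stereocentre disappears.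

Step 8
Reactants: 14 2-[2-(4-{5-[2-(3-bromophenyl)ethyl]-2-methoxyphenoxy}phenyl)ethyl]-4-methoxyphenol
Product: 15 macrocyclic bis(bibenzyl) dimethyl ether (18-membered ring; ring A oxygen bound to C3 of ring D; OMe on ring A para to that oxygen and OMe on ring C ortho to the ring B–O–ring C oxygen)
Conditions: CuI (30 mol %), N,N-dimethylglycine hydrochloride (60 mol %), Cs2CO3 (3 equiv), degassed 1,4-dioxane, 100 °C, syringe-pump addition to 2 mM, Ar
Reagents that add atoms: none
Why: Ligand-accelerated intramolecular Ullmann diaryl ether synthesis, in which the only free phenol (ring A) is bound to copper and displaces the only aryl halide (ring D bromide), and in which slow addition at millimolar concentration favours closure of the 18-membered ring over oligomers, as in known Ullmann closures of macrocyclic diaryl ethers.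

Step 9
Reactants: 15 macrocyclic bis(bibenzyl) dimethyl ether
Product: 16 target CNP0135015.0 (macrocyclic bis(bibenzyl) diol)
Conditions: BBr3 (6 equiv), CH2Cl2, −78 °C → rt; then H2O
Reagents that add atoms: none
Why: Lewis-acid ether cleavage with BBr3, in which boron binds each methoxy oxygen and bromide attacks the methyl carbon by SN2, while the two diaryl ether oxygens offer no sp3 carbon for this attack and the macrocycle stays closed.

**Compound list**

1 | 3-bromobenzyl bromide | BrCc1cccc(Br)c1 | starting material
2 | (3-bromobenzyl)triphenylphosphonium bromide | [Br-].Brc1cccc(C[P+](c2ccccc2)(c2ccccc2)c2ccccc2)c1 | intermediate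
3 | isovanillin | COc1ccc(C=O)cc1O | starting material
4 | 3-bromobenzylidene(triphenyl)phosphorane (not isolated) | Brc1cccc(C=P(c2ccccc2)(c2ccccc2)c2ccccc2)c1 | intermediate
5 | 5-[2-(3-bromophenyl)ethenyl]-2-methoxyphenol, E/Z mixture | COc1ccc(C=Cc2cccc(Br)c2)cc1O | intermediate
6 | 5-[2-(3-bromophenyl)ethyl]-2-methoxyphenol | COc1ccc(CCc2cccc(Br)c2)cc1O | intermediate
7 | 4-fluorobenzaldehyde | O=Cc1ccc(F)cc1 | starting material
8 | 4-{5-[2-(3-bromophenyl)ethyl]-2-methoxyphenoxy}benzaldehyde | COc1ccc(CCc2cccc(Br)c2)cc1Oc1ccc(C=O)cc1 | intermediate
9 | 1-bromo-3-{2-[3-(4-ethenylphenoxy)-4-methoxyphenyl]ethyl}benzene | C=Cc1ccc(cc1)Oc1cc(ccc1OC)CCc1cccc(Br)c1 | intermediate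
10 | 4-methoxyphenol | COc1ccc(O)cc1 | starting material
11 | 4-methoxyphenoxenium ion (not isolated) | C[O+]=C1C=CC(=O)C=C1 | intermediate
12 | (±)-2-(4-{5-[2-(3-bromophenyl)ethyl]-2-methoxyphenoxy}phenyl)-5-methoxy-2,3-dihydro-1-benzofuran, racemic at C2 | COc1ccc2OC(Cc2c1)c1ccc(cc1)Oc1cc(ccc1OC)CCc1cccc(Br)c1 | intermediate
13 | ring-opened benzylic cation (not isolated) | COc1ccc(O)c(C[CH+]c2ccc(cc2)Oc2cc(ccc2OC)CCc2cccc(Br)c2)c1 | intermediate
14 | 2-[2-(4-{5-[2-(3-bromophenyl)ethyl]-2-methoxyphenoxy}phenyl)ethyl]-4-methoxyphenol | COc1ccc(O)c(CCc2ccc(cc2)Oc2cc(ccc2OC)CCc2cccc(Br)c2)c1 | intermediate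
15 | macrocyclic bis(bibenzyl) dimethyl ether | COc1ccc2c(c1)CCc1ccc(cc1)Oc1cc(ccc1OC)CCc1cccc(c1)O2 | intermediate
16 | CNP0135015.0, macrocyclic bis(bibenzyl) diol | Oc1ccc2c(c1)CCc1ccc(cc1)Oc1cc(ccc1O)CCc1cccc(c1)O2 | target

Total step count: 9
Longest linear sequence: 9 steps (1 → 2 → 5 → 6 → 8 → 9 → 12 → 14 → 15 → 16)

**Three steps most likely to fail**

**Step 6.**
- What may go wrong: the terminal styrene may oligomerise under the acid released by the oxidant or through its own radical cation. The phenol may be over-oxidised or couple with itself before the alkene traps it. The electron-rich product may also be oxidised further.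
- Fallback: oxidation is separated from bond formation, so that 9 never meets an oxidant or light.
  - It sets out from 10, which PhI(OAc)2 in MeOH at 0 °C should convert into 4,4-dimethoxycyclohexa-2,5-dien-1-one F1, isolated.
  - F1 and 9 are then combined with catalytic C6F5CO2H in (CF3)2CHOH–CH2Cl2 at rt. This is the known acid-catalysed [3+2] coupling of quinone monoketals with styrenes: ionisation of the ketal gives the same cation 11 and the same two bonds form.
  - The fallback comes back to the route at 12.

**Step 7.**
- What may go wrong: the cation may re-close to the dihydrofuran faster than the silane captures it, so that nothing is cleaved. It may instead alkylate the electron-rich rings of a second molecule (Friedel–Crafts oligomerisation).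
- Fallback: the same C(ring A)–C bond is made from the same styrene without ever forming the temporary C–O bond.
  - It sets out from 10, which NIS with catalytic TsOH in MeCN should iodinate next to the hydroxyl group to give 2-iodo-4-methoxyphenol F2.
  - A Heck reaction of F2 with 9 follows (Pd(OAc)2, Bu4NCl, NaHCO3, DMF, 60 °C). Zerovalent palladium inserts into the carbon–iodine bond far faster than into the ring D carbon–bromine bond.
  - This should give (E)-2-[2-(4-{5-[2-(3-bromophenyl)ethyl]-2-methoxyphenoxy}phenyl)ethenyl]-4-methoxyphenol F3.
  - Diimide reduction of F3 (TsNHNH2, NaOAc, DME–H2O, reflux) saturates the alkene with the bromide retained. The fallback comes back to the route at 14.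

**Step 8.**
- What may go wrong: intermolecular etherification may outrun ring closure. The bromide may be lost by protodebromination at 100 °C. The electron-rich phenoxide may be oxidised by traces of air.
- Fallback: the polarity of ring D is inverted and the ring is closed oxidatively at room temperature.
  - It sets out from 14, treated with n-BuLi (2.2 equiv, THF, −78 °C; phenol deprotonation, then bromine–lithium exchange), then B(OiPr)3 and 1 M HCl.
  - This should give (3-{2-[3-(4-[2-(2-hydroxy-5-methoxyphenyl)ethyl]phenoxy)-4-methoxyphenyl]ethyl}phenyl)boronic acid F4.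
  - An intramolecular Chan–Lam coupling follows (Cu(OAc)2, pyridine, 4 Å molecular sieves, CH2Cl2, dry air, rt, 1–2 mM), a reaction type known for macrocyclic diaryl ethers. The fallback comes back to the route at 15.

**Further compounds**

F1 | step 6 | 4,4-dimethoxycyclohexa-2,5-dien-1-one | COC1(OC)C=CC(=O)C=C1
F2 | step 7 | 2-iodo-4-methoxyphenol | COc1ccc(O)c(I)c1
F3 | step 7 | (E)-2-[2-(4-{5-[2-(3-bromophenyl)ethyl]-2-methoxyphenoxy}phenyl)ethenyl]-4-methoxyphenol | COc1ccc(O)c(/C=C/c2ccc(cc2)Oc2cc(ccc2OC)CCc2cccc(Br)c2)c1
F4 | step 8 | (3-{2-[3-(4-[2-(2-hydroxy-5-methoxyphenyl)ethyl]phenoxy)-4-methoxyphenyl]ethyl}phenyl)boronic acid | COc1ccc(O)c(CCc2ccc(cc2)Oc2cc(ccc2OC)CCc2cccc(c2)B(O)O)c1
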